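**Plan**
Retrosynthesis: the acetates and the butenolide are removed first (C12–C13 by Suzuki coupling, C11=C12 by chromium olefination). The C7/C8 diol is traced to a C7=C8 alkene, and C9–C11 is cut by a [2,3]-Wittig–Still shift from a C7 ether. C3–C4 and C5–C10 are cut last, together.
Enabling feature: ring A is a cyclohexene in which the C3=C4 bond and the C5–C10 fusion bond flank the C4–C5 unit. C4–C5 can therefore be the carbonyl-conjugated bond of an allenyl ketone (C6=O) and C10–C1–C2–C3 a 2-silyloxy diene, tied by C6–C9, the future ring B.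
Helpers: the distal allene bond becomes C18 and, after conjugation with the C2 ketone, the C3=C4 alkene. The C2 ketone is removed later through its dithiolane, and the stannylmethyl ether on C7 is consumed in the sigmatropic shift.
Forward order: a linear chain is built in nine steps; step 10 closes rings A and B together; then follow the C9 quaternary centre, the ring B oxygens, C2 deoxygenation and the side chain.
Stereochemistry: a single carbinol (C7) from a Noyori reduction directs C5/C10 in the cycloaddition, is transferred to C9 by the sigmatropic shift and is then lost. C6 comes from hydride attack anti to C19, and C7/C8 from osmylation anti to the 6β-hydroxyl. Alkene geometries come from anti-carbomagnesiation (C8=C9), Wittig reaction (C10=C1) and Takai–Utimoto olefination (C11=C12).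

Key step: step 10

Remark: clerodane numbers are used for every compound (ring A C1–C5 and C10, ring B C5–C10, methyls C17 on C8, C18 on C4, C19 on C5, C20 on C9, side chain C11–C16); in bicyclic compounds β is the face of the C19 methyl, H-10 is α (trans fusion), and C20 and C17 are β wherever C9 and C8 are sp3.

Step 1
Reactants: 1 ethyl 2,2-diethoxyacetate; 2 prop-1-yn-1-ylmagnesium bromide
Product: 3 1,1-diethoxypent-3-yn-2-one
Conditions: THF, −78 °C to −30 °C; aq. NH4Cl
Reagents that add atoms: none
Why: Acylation of an alkynyl Grignard reagent by an α,α-dialkoxy ester should stop at the ketone because the chelated tetrahedral magnesium alkoxide collapses only on work-up.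

Step 2
Reactants: 3 1,1-diethoxypent-3-yn-2-one
Product: 4 (R)-1,1-diethoxypent-3-yn-2-ol
Conditions: Ru[(S,S)-TsNCH(Ph)CH(Ph)NH](p-cymene) (1 mol%), i-PrOH, rt
Reagents that add atoms: none
Why: Noyori asymmetric transfer hydrogenation of an ynone, in which the (S,S)-catalyst places the alkynyl group as it does for simple ynones, should set C7 with the R descriptor because the diethoxymethyl group outranks the alkynyl group.

Step 3
Reactants: 4 (R)-1,1-diethoxypent-3-yn-2-ol
Product: 6 (R,Z)-1,1-diethoxy-4-iodo-3-methylpent-3-en-2-ol, via cyclic alkenylmagnesium alkoxide 5 (not isolated)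
Conditions: MeMgBr (3.5 equiv), CuI (0.2 equiv), Et2O/THF, 0 °C to reflux; then I2, −78 °C to 0 °C
Reagents that add atoms: methylmagnesium bromide (C[Mg]Br); iodine ([I][I])
Why: Alkoxide-directed anti-carbomagnesiation of a propargylic alcohol under CuI catalysis places the new methyl (C17) on C8 and magnesium on C9 inside a five-membered chelate, so that iodinolysis with retention should give the tetrasubstituted alkene with C7 and iodine cis, the geometry ring B needs.

Step 4
Reactants: 6 (R,Z)-1,1-diethoxy-4-iodo-3-methylpent-3-en-2-ol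
Product: 7 (R,Z)-tributyl{[(1,1-diethoxy-4-iodo-3-methylpent-3-en-2-yl)oxy]methyl}stannane
Conditions: KH, THF, 0 °C; Bu3SnCH2I, 0 °C to rt
Reagents that add atoms: (iodomethyl)tributylstannane (CCCC[Sn](CCCC)(CCCC)CI)
Why: Williamson etherification of the potassium alkoxide installs the Wittig–Still handle without touching the C7 configuration or the fully substituted alkenyl iodide, which has no hydrogen for elimination.

Step 5
Reactants: 7 (R,Z)-tributyl{[(1,1-diethoxy-4-iodo-3-methylpent-3-en-2-yl)oxy]methyl}stannane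
Product: 9 (R,Z)-5,5-diethoxy-2,3-dimethyl-4-[(tributylstannyl)methoxy]pent-2-enal, via alkenylmagnesium chloride 8 (not isolated)
Conditions: i-PrMgCl·LiCl, THF, −20 °C to rt; DMF, 0 °C; aq. NH4Cl
Reagents that add atoms: N,N-dimethylformamide (CN(C)C=O)
Why: Iodine–magnesium exchange, helped by chelation of magnesium by the cis allylic ether oxygen, should give a configurationally stable alkenylmagnesium species that is formylated by DMF (Bouveault aldehyde synthesis) while the carbon–tin bond stays inert to magnesium reagents.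

Step 6
Reactants: 9 (R,Z)-5,5-diethoxy-2,3-dimethyl-4-[(tributylstannyl)methoxy]pent-2-enal; 10 1-(triphenyl-λ5-phosphanylidene)propan-2-one
Product: 11 (3E,5Z,7R)-8,8-diethoxy-5,6-dimethyl-7-[(tributylstannyl)methoxy]octa-3,5-dien-2-one
Conditions: PhMe, 90 °C
Reagents that add atoms: none
Why: Wittig olefination with a stabilized ylide should give the E-enone (C10=C1) and cannot disturb the tetrasubstituted C8=C9 alkene.

Step 7
Reactants: 11 (3E,5Z,7R)-8,8-diethoxy-5,6-dimethyl-7-[(tributylstannyl)methoxy]octa-3,5-dien-2-one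
Product: 12 (2R,3Z,5E)-3,4-dimethyl-7-oxo-2-[(tributylstannyl)methoxy]octa-3,5-dienal
Conditions: TFA/H2O (9:1), CH2Cl2, 0 °C
Reagents that add atoms: water (O)
Why: Acid-catalysed acetal hydrolysis unmasks the C6 aldehyde, and short cold exposure should limit enolization of the α-alkoxy aldehyde and protodestannylation.

Step 8
Reactants: 12 (2R,3Z,5E)-3,4-dimethyl-7-oxo-2-[(tributylstannyl)methoxy]octa-3,5-dienal; 13 1-bromobut-2-yne
Product: 14 (3E,5Z,7R)-8-hydroxy-5,6,9-trimethyl-7-[(tributylstannyl)methoxy]undeca-3,5,9,10-tetraen-2-one (both C8 epimers)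
Conditions: indium powder (In), DMF, rt
Reagents that add atoms: none
Why: The indium-mediated Barbier reaction of a γ-substituted propargyl bromide reacts through the propargylindium species in SE2′ fashion to give the α-allenyl carbinol and is selective for the aldehyde over the enone, while the new carbinol configuration is irrelevant because C6 is oxidized next.

Step 9
Reactants: 14 (3E,5Z,7R)-8-hydroxy-5,6,9-trimethyl-7-[(tributylstannyl)methoxy]undeca-3,5,9,10-tetraen-2-one
Product: 15 (3E,5Z,7R)-5,6,9-trimethyl-7-[(tributylstannyl)methoxy]undeca-3,5,9,10-tetraene-2,8-dione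
Conditions: Dess–Martin periodinane, NaHCO3, CH2Cl2, 0 °C
Reagents that add atoms: none
Why: Dess–Martin oxidation under buffered, non-basic conditions should convert the allenyl carbinol into the allenyl ketone without isomerizing the allene or epimerizing C7.

Step 10
Reactants: 15 (3E,5Z,7R)-5,6,9-trimethyl-7-[(tributylstannyl)methoxy]undeca-3,5,9,10-tetraene-2,8-dione
Product: 17 2-[(tert-butyldimethylsilyl)oxy]-7α-[(tributylstannyl)methoxy]-11,12,13,14,15,16-hexanorcleroda-1,4(18),8-trien-6-one, via silyl dienol ether 16 (not isolated)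
Conditions: TBSOTf, i-Pr2NEt, CH2Cl2, −78 °C to rt, then 40 °C; Et3N-deactivated silica
Reagents that add atoms: tert-butyldimethylsilyl trifluoromethanesulfonate (CC(C)(C)[Si](C)(C)OS(=O)(=O)C(F)(F)F)
Why: Soft enolization of the methyl ketone gives the cross-conjugated 2-silyloxy diene C10=C1–C2(OTBS)=C3, which undergoes a concerted, asynchronous intramolecular Diels–Alder reaction with the carbonyl-conjugated C4=C5 bond of the allenyl ketone, forming C3–C4 and C5–C10 with the electronically matched pairing of the nucleophilic diene terminus C3 and the electrophilic allene carbon C4. The closest known reaction type is the intramolecular Diels–Alder reaction of in situ generated 2-silyloxy dienes with tethered enones, together with the use of allenyl ketones as dienophiles. Ring A is closed by the suprafacial [4+2] cycloaddition itself and ring B by the four-atom tether C6–C9 in the anti (exo-tether) mode, the only mode open to a planar s-trans C8=C9–C10=C1 unit whose tether leaves C8 cis to C10; this places the C6 carbonyl exo and the C19 methyl endo and should give the trans relationship of C19 and H-10. The diene face is chosen by C7: the C7–H bond eclipses the C8 methyl to minimize allylic strain, so the dienophile arm and the alkoxy group lie on opposite faces and C5 should add to C10 anti to the C7 oxygen. The step needs regioselectivity for the conjugated bond of the allene, whose distal bond survives as the C4 methylidene, and chemoselective enolization of the methyl ketone over the hindered C7–H, which the unhindered methyl group, the bulky base and the low temperature should secure.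

Step 11
Reactants: 17 2-[(tert-butyldimethylsilyl)oxy]-7α-[(tributylstannyl)methoxy]-11,12,13,14,15,16-hexanorcleroda-1,4(18),8-trien-6-one
Product: 18 2-[(tert-butyldimethylsilyl)oxy]-7α-[(tributylstannyl)methoxy]-11,12,13,14,15,16-hexanorcleroda-1,4(18),8-trien-6β-ol
Conditions: NaBH4, MeOH/CH2Cl2, −40 °C to 0 °C
Reagents that add atoms: none
Why: Borohydride reduction should deliver hydride to C6 from the α face, anti to the axial C19 methyl on the neighbouring quaternary carbon, to give the equatorial 6β-alcohol while the silyl enol ether is inert.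

Step 12
Reactants: 18 2-[(tert-butyldimethylsilyl)oxy]-7α-[(tributylstannyl)methoxy]-11,12,13,14,15,16-hexanorcleroda-1,4(18),8-trien-6β-ol
Product: 20 2-[(tert-butyldimethylsilyl)oxy]-12,13,14,15,16-pentanorcleroda-1,4(18),7-triene-6β,11-diol, via dilithio alkoxide 19 (not isolated)
Conditions: n-BuLi (2.5 equiv), THF, −78 °C to −20 °C; aq. NH4Cl
Reagents that add atoms: none
Why: In this Wittig–Still [2,3]-sigmatropic rearrangement tin–lithium exchange gives the α-alkoxymethyllithium, which should add suprafacially so that the C9–C11 bond forms on the α face where the C7–O bond was, setting the C9 quaternary centre (C20 β, C11 α) and moving the alkene to C7=C8.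

Step 13
Reactants: 20 2-[(tert-butyldimethylsilyl)oxy]-12,13,14,15,16-pentanorcleroda-1,4(18),7-triene-6β,11-diol
Product: 22 6β,11-dihydroxy-12,13,14,15,16-pentanorcleroda-3,7-dien-2-one, via β,γ-unsaturated ketone 21 (not isolated)
Conditions: TBAF, THF, 0 °C; then DBU, rt
Reagents that add atoms: none
Why: Fluoride cleavage of the silyl enol ether gives the C2 ketone, and base-mediated conjugation should move the exocyclic C4=C18 bond into the ring to give the more stable 4-methyl-3-en-2-one, which fixes the C3=C4 position and turns C18 into the methyl group.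

Step 14
Reactants: 22 6β,11-dihydroxy-12,13,14,15,16-pentanorcleroda-3,7-dien-2-one
Product: 23 6β,7α,8α,11-tetrahydroxy-12,13,14,15,16-pentanorclerod-3-en-2-one
Conditions: OsO4 (5 mol%), NMO, acetone/H2O, rt
Reagents that add atoms: N-methylmorpholine N-oxide (C[N+]1([O-])CCOCC1); water (O); osmium tetroxide as catalytic oxygen carrier (O=[Os](=O)(=O)=O)
Why: Upjohn dihydroxylation should attack the electron-rich C7=C8 alkene in preference to the electron-poor enone and from the α face, anti to the allylic 6β-hydroxyl (Kishi's rule) and to the axial C19 and C20 methyls, setting C7 and C8 in one syn addition.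

Step 15
Reactants: 23 6β,7α,8α,11-tetrahydroxy-12,13,14,15,16-pentanorclerod-3-en-2-one
Product: 24 2,2-(ethane-1,2-diyldisulfanediyl)-12,13,14,15,16-pentanorclerod-3-ene-6β,7α,8α,11-tetraol
Conditions: HSCH2CH2SH, BF3·OEt2, MeOH, rt
Reagents that add atoms: ethane-1,2-dithiol (SCCS)
Why: Lewis acid-catalysed thioketalization of the unhindered C2 enone carbonyl should give the dithiolane without moving the β,β-disubstituted double bond and in the presence of free hydroxyls, as in the protection of steroidal 4-en-3-ones.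

Step 16
Reactants: 24 2,2-(ethane-1,2-diyldisulfanediyl)-12,13,14,15,16-pentanorclerod-3-ene-6β,7α,8α,11-tetraol
Product: 25 12,13,14,15,16-pentanorclerod-3-ene-6β,7α,8α,11-tetraol
Conditions: Raney nickel (W-2), EtOH, 60 °C
Reagents that add atoms: none
Why: Mozingo desulfurization replaces both C–S bonds at C2 by C–H and should leave the hindered trisubstituted C3=C4 alkene in place, as in the conversion of steroidal 4-en-3-one thioketals into 4-enes.

Step 17
Reactants: 25 12,13,14,15,16-pentanorclerod-3-ene-6β,7α,8α,11-tetraol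
Product: 26 6β,7α,8α-trihydroxy-12,13,14,15,16-pentanorclerod-3-en-11-al
Conditions: TEMPO (cat.), PhI(OAc)2, CH2Cl2, rt
Reagents that add atoms: none
Why: Oxoammonium (TEMPO) oxidation is selective for the primary C11 alcohol over the hindered secondary and tertiary hydroxyls and stops at the aldehyde under non-basic conditions.

Step 18
Reactants: 26 6β,7α,8α-trihydroxy-12,13,14,15,16-pentanorclerod-3-en-11-al
Product: 27 (11E)-12-(4,4,5,5-tetramethyl-1,3,2-dioxaborolan-2-yl)-13,14,15,16-tetranorcleroda-3,11-diene-6β,7α,8α-triol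
Conditions: CrCl2, Cl2CHB(pin), LiI, THF, rt
Reagents that add atoms: 2-(dichloromethyl)-4,4,5,5-tetramethyl-1,3,2-dioxaborolane (ClC(Cl)B1OC(C)(C)C(C)(C)O1)
Why: Takai–Utimoto olefination with the geminal dichromium reagent should convert the hindered aldehyde into the (E)-alkenylboronate (C11=C12) under non-basic conditions that avoid retro-aldol cleavage of the β-hydroxy aldehyde.

Step 19
Reactants: 27 (11E)-12-(4,4,5,5-tetramethyl-1,3,2-dioxaborolan-2-yl)-13,14,15,16-tetranorcleroda-3,11-diene-6β,7α,8α-triol; 28 4-bromofuran-2(5H)-one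
Product: 29 (11E)-6β,7α,8α-trihydroxycleroda-3,11,13-trien-15,16-olide
Conditions: PdCl2(dppf) (5 mol%), K3PO4, THF/H2O, 45 °C
Reagents that add atoms: none
Why: Suzuki–Miyaura coupling of the (E)-alkenylboronate with the β-bromobutenolide should form C12–C13 with retention of the alkene geometry.

Step 20
Reactants: 29 (11E)-6β,7α,8α-trihydroxycleroda-3,11,13-trien-15,16-olide
Product: 30 (11E)-6β,7α-diacetoxy-8α-hydroxycleroda-3,11,13-trien-15,16-olide
Conditions: Ac2O, pyridine, DMAP (cat.), CH2Cl2, rt
Reagents that add atoms: acetic anhydride (CC(=O)OC(C)=O)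
Why: DMAP-catalysed acetylation should esterify the two secondary hydroxyls at C6 and C7 and leave the hindered tertiary C8 hydroxyl free.

**Compound list**
1 | ethyl 2,2-diethoxyacetate | CCOC(OCC)C(=O)OCC | starting material
2 | prop-1-yn-1-ylmagnesium bromide (THF solution) | CC#C[Mg]Br | starting material
3 | 1,1-diethoxypent-3-yn-2-one | CCOC(OCC)C(=O)C#CC | intermediate
4 | (R)-1,1-diethoxypent-3-yn-2-ol | CCOC(OCC)[C@H](O)C#CC | intermediate
5 | (R)-5-(diethoxymethyl)-3,4-dimethyl-2,5-dihydro-1,2-oxamagnesole (cyclic alkenylmagnesium alkoxide) | CCOC(OCC)[C@@H]1O[Mg]C(C)=C1C | intermediate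
6 | (R,Z)-1,1-diethoxy-4-iodo-3-methylpent-3-en-2-ol | CCOC(OCC)[C@H](O)/C(C)=C(\I)C | intermediate
7 | (R,Z)-tributyl{[(1,1-diethoxy-4-iodo-3-methylpent-3-en-2-yl)oxy]methyl}stannane | CCOC(OCC)[C@H](OC[Sn](CCCC)(CCCC)CCCC)/C(C)=C(\I)C | intermediate
8 | alkenylmagnesium chloride from 7 (iodine replaced by MgCl, Z geometry kept) | CCOC(OCC)[C@H](OC[Sn](CCCC)(CCCC)CCCC)/C(C)=C(\[Mg]Cl)C | intermediate
9 | (R,Z)-5,5-diethoxy-2,3-dimethyl-4-[(tributylstannyl)methoxy]pent-2-enal | CCOC(OCC)[C@H](OC[Sn](CCCC)(CCCC)CCCC)/C(C)=C(\C=O)C | intermediate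
10 | 1-(triphenyl-λ5-phosphanylidene)propan-2-one | CC(=O)C=P(c1ccccc1)(c1ccccc1)c1ccccc1 | starting material
11 | (3E,5Z,7R)-8,8-diethoxy-5,6-dimethyl-7-[(tributylstannyl)methoxy]octa-3,5-dien-2-one | CCOC(OCC)[C@H](OC[Sn](CCCC)(CCCC)CCCC)/C(C)=C(C)\C=C\C(C)=O | intermediate
12 | (2R,3Z,5E)-3,4-dimethyl-7-oxo-2-[(tributylstannyl)methoxy]octa-3,5-dienal | O=C[C@H](OC[Sn](CCCC)(CCCC)CCCC)/C(C)=C(C)\C=C\C(C)=O | intermediate
13 | 1-bromobut-2-yne | CC#CCBr | starting material
14 | (3E,5Z,7R)-8-hydroxy-5,6,9-trimethyl-7-[(tributylstannyl)methoxy]undeca-3,5,9,10-tetraen-2-one (both C8 epimers) | C=C=C(C)C(O)[C@H](OC[Sn](CCCC)(CCCC)CCCC)/C(C)=C(C)\C=C\C(C)=O | intermediate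
15 | (3E,5Z,7R)-5,6,9-trimethyl-7-[(tributylstannyl)methoxy]undeca-3,5,9,10-tetraene-2,8-dione | C=C=C(C)C(=O)[C@H](OC[Sn](CCCC)(CCCC)CCCC)/C(C)=C(C)\C=C\C(C)=O | intermediate
16 | (5R,6Z,8E)-10-[(tert-butyldimethylsilyl)oxy]-3,6,7-trimethyl-5-[(tributylstannyl)methoxy]undeca-1,2,6,8,10-pentaen-4-one | C=C=C(C)C(=O)[C@H](OC[Sn](CCCC)(CCCC)CCCC)/C(C)=C(C)\C=C\C(=C)O[Si](C)(C)C(C)(C)C | intermediate
17 | 2-[(tert-butyldimethylsilyl)oxy]-7α-[(tributylstannyl)methoxy]-11,12,13,14,15,16-hexanorcleroda-1,4(18),8-trien-6-one | O=C1[C@H](OC[Sn](CCCC)(CCCC)CCCC)C(C)=C(C)[C@H]2C=C(O[Si](C)(C)C(C)(C)C)CC(=C)[C@]12C | intermediate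
18 | 2-[(tert-butyldimethylsilyl)oxy]-7α-[(tributylstannyl)methoxy]-11,12,13,14,15,16-hexanorcleroda-1,4(18),8-trien-6β-ol | O[C@H]1[C@H](OC[Sn](CCCC)(CCCC)CCCC)C(C)=C(C)[C@H]2C=C(O[Si](C)(C)C(C)(C)C)CC(=C)[C@]12C | intermediate
19 | dilithio derivative of 18 (6β-OLi, 7α-OCH2Li) | [Li]O[C@H]1[C@H](OC[Li])C(C)=C(C)[C@H]2C=C(O[Si](C)(C)C(C)(C)C)CC(=C)[C@]12C | intermediate
20 | 2-[(tert-butyldimethylsilyl)oxy]-12,13,14,15,16-pentanorcleroda-1,4(18),7-triene-6β,11-diol | O[C@H]1C=C(C)[C@](C)(CO)[C@H]2C=C(O[Si](C)(C)C(C)(C)C)CC(=C)[C@]12C | intermediate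
21 | 6β,11-dihydroxy-12,13,14,15,16-pentanorcleroda-4(18),7-dien-2-one | O[C@H]1C=C(C)[C@](C)(CO)[C@H]2CC(=O)CC(=C)[C@]12C | intermediate
22 | 6β,11-dihydroxy-12,13,14,15,16-pentanorcleroda-3,7-dien-2-one | O[C@H]1C=C(C)[C@](C)(CO)[C@H]2CC(=O)C=C(C)[C@]12C | intermediate
23 | 6β,7α,8α,11-tetrahydroxy-12,13,14,15,16-pentanorclerod-3-en-2-one | O[C@H]1[C@H](O)[C@](C)(O)[C@](C)(CO)[C@H]2CC(=O)C=C(C)[C@]12C | intermediate
24 | 2,2-(ethane-1,2-diyldisulfanediyl)-12,13,14,15,16-pentanorclerod-3-ene-6β,7α,8α,11-tetraol | O[C@H]1[C@H](O)[C@](C)(O)[C@](C)(CO)[C@H]2CC3(SCCS3)C=C(C)[C@]12C | intermediate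
25 | 12,13,14,15,16-pentanorclerod-3-ene-6β,7α,8α,11-tetraol | O[C@H]1[C@H](O)[C@](C)(O)[C@](C)(CO)[C@H]2CCC=C(C)[C@]12C | intermediate
26 | 6β,7α,8α-trihydroxy-12,13,14,15,16-pentanorclerod-3-en-11-al | O[C@H]1[C@H](O)[C@](C)(O)[C@](C)(C=O)[C@H]2CCC=C(C)[C@]12C | intermediate
27 | (11E)-12-(4,4,5,5-tetramethyl-1,3,2-dioxaborolan-2-yl)-13,14,15,16-tetranorcleroda-3,11-diene-6β,7α,8α-triol | O[C@H]1[C@H](O)[C@](C)(O)[C@](C)(/C=C/B3OC(C)(C)C(C)(C)O3)[C@H]2CCC=C(C)[C@]12C | intermediate
28 | 4-bromofuran-2(5H)-one | BrC1=CC(=O)OC1 | starting material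
29 | (11E)-6β,7α,8α-trihydroxycleroda-3,11,13-trien-15,16-olide | O[C@H]1[C@H](O)[C@](C)(O)[C@](C)(/C=C/C3=CC(=O)OC3)[C@H]2CCC=C(C)[C@]12C | intermediate
30 | (11E)-6β,7α-diacetoxy-8α-hydroxycleroda-3,11,13-trien-15,16-olide, (5R,6R,7S,8R,9R,10S) | CC(=O)O[C@H]1[C@H](OC(C)=O)[C@](C)(O)[C@](C)(/C=C/C2=CC(=O)OC2)[C@H]2CCC=C(C)[C@]12C | target

Total step count: 20. Longest linear sequence: 20 steps, from 1 to 30.

**Steps most likely to fail**

Step 10. The process at risk is the in-flask enolization: the C6 ketone may enolize toward C7 and erase the only stereocentre, or the amine may trigger oligomerization of the allenyl ketone before the diene has formed. The fallback separates diene formation from the allenyl ketone and runs a purely thermal cycloaddition. It sets out from 14. Acetylation (Ac2O, pyridine) gives the C6 acetate (3E,5Z,7R)-5,6,9-trimethyl-2-oxo-7-[(tributylstannyl)methoxy]undeca-3,5,9,10-tetraen-8-yl acetate F1. TBSOTf/Et3N at −78 °C then gives the silyl dienol ether acetate F2, and i-Bu2AlH at −78 °C frees the allenyl carbinol F3. Dess–Martin oxidation gives 16, now isolated, which is warmed in toluene (60–80 °C, BHT) and should close to 17, where the route is rejoined.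

Step 12. The process at risk is the sigmatropic shift itself: because the C7–O bond is pseudo-equatorial and the alkene terminus is fully substituted, a [1,2]-shift or simple protonation of the carbanion may outrun the [2,3]-shift. The fallback replaces it by a thermal [3,3]-shift followed by loss of one carbon. It sets out from 18. Acetylation gives the 6β-acetate F4, and TBAF then DBU gives the ring A enone F5. Iodine cleaves the carbon–tin bond, and aqueous work-up of the iodomethyl ether frees the 7α-alcohol F6. Johnson–Claisen rearrangement (MeC(OEt)3, EtCO2H cat., xylene, 140 °C) gives the C9 acetic ester F7, and LiOH gives the hydroxy acid F8. Its N-hydroxypyridine-2-thione ester F9 (Barton ester, DCC) is photolysed under O2 with t-BuSH and the hydroperoxide is reduced with P(OMe)3. The resulting nor-alcohol is 22, where the route is rejoined.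

Step 5. The process at risk is the iodine–magnesium exchange, which may be slow or incomplete at the electron-rich, fully substituted alkenyl iodide. The fallback introduces C10 as an electrophile at the carbomagnesiation stage. It sets out from 4: the magnesium chelate 5 is quenched with paraformaldehyde instead of iodine to give (R,Z)-5,5-diethoxy-2,3-dimethylpent-2-ene-1,4-diol F10. TBSCl/imidazole gives the primary silyl ether F11, KH/Bu3SnCH2I the stannylmethyl ether F12, and TBAF the primary allylic alcohol F13. MnO2 oxidation gives 9, where the route is rejoined.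

**Further compounds**
F1 | step 10 | (3E,5Z,7R)-5,6,9-trimethyl-2-oxo-7-[(tributylstannyl)methoxy]undeca-3,5,9,10-tetraen-8-yl acetate (both C8 epimers) | C=C=C(C)C(OC(C)=O)[C@H](OC[Sn](CCCC)(CCCC)CCCC)/C(C)=C(C)\C=C\C(C)=O
F2 | step 10 | (5R,6Z,8E)-10-[(tert-butyldimethylsilyl)oxy]-3,6,7-trimethyl-5-[(tributylstannyl)methoxy]undeca-1,2,6,8,10-pentaen-4-yl acetate (both C4 epimers) | C=C=C(C)C(OC(C)=O)[C@H](OC[Sn](CCCC)(CCCC)CCCC)/C(C)=C(C)\C=C\C(=C)O[Si](C)(C)C(C)(C)C
F3 | step 10 | (5R,6Z,8E)-10-[(tert-butyldimethylsilyl)oxy]-3,6,7-trimethyl-5-[(tributylstannyl)methoxy]undeca-1,2,6,8,10-pentaen-4-ol (both C4 epimers) | C=C=C(C)C(O)[C@H](OC[Sn](CCCC)(CCCC)CCCC)/C(C)=C(C)\C=C\C(=C)O[Si](C)(C)C(C)(C)C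
F4 | step 12 | 6β-acetoxy-2-[(tert-butyldimethylsilyl)oxy]-7α-[(tributylstannyl)methoxy]-11,12,13,14,15,16-hexanorcleroda-1,4(18),8-triene | CC(=O)O[C@H]1[C@H](OC[Sn](CCCC)(CCCC)CCCC)C(C)=C(C)[C@H]2C=C(O[Si](C)(C)C(C)(C)C)CC(=C)[C@]12C
F5 | step 12 | 6β-acetoxy-7α-[(tributylstannyl)methoxy]-11,12,13,14,15,16-hexanorcleroda-3,8-dien-2-one | CC(=O)O[C@H]1[C@H](OC[Sn](CCCC)(CCCC)CCCC)C(C)=C(C)[C@H]2CC(=O)C=C(C)[C@]12C
F6 | step 12 | 6β-acetoxy-7α-hydroxy-11,12,13,14,15,16-hexanorcleroda-3,8-dien-2-one | CC(=O)O[C@H]1[C@H](O)C(C)=C(C)[C@H]2CC(=O)C=C(C)[C@]12C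
F7 | step 12 | ethyl 6β-acetoxy-2-oxo-13,14,15,16-tetranorcleroda-3,7-dien-12-oate | CC(=O)O[C@H]1C=C(C)[C@](C)(CC(=O)OCC)[C@H]2CC(=O)C=C(C)[C@]12C
F8 | step 12 | 6β-hydroxy-2-oxo-13,14,15,16-tetranorcleroda-3,7-dien-12-oic acid | O[C@H]1C=C(C)[C@](C)(CC(=O)O)[C@H]2CC(=O)C=C(C)[C@]12C
F9 | step 12 | 2-thioxopyridin-1(2H)-yl 6β-hydroxy-2-oxo-13,14,15,16-tetranorcleroda-3,7-dien-12-oate (Barton ester) | O[C@H]1C=C(C)[C@](C)(CC(=O)ON3C=CC=CC3=S)[C@H]2CC(=O)C=C(C)[C@]12C
F10 | step 5 | (R,Z)-5,5-diethoxy-2,3-dimethylpent-2-ene-1,4-diol | CCOC(OCC)[C@H](O)/C(C)=C(\CO)C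
F11 | step 5 | (R,Z)-5-[(tert-butyldimethylsilyl)oxy]-1,1-diethoxy-3,4-dimethylpent-3-en-2-ol | CCOC(OCC)[C@H](O)/C(C)=C(\CO[Si](C)(C)C(C)(C)C)C
F12 | step 5 | (R,Z)-tert-butyl({5,5-diethoxy-2,3-dimethyl-4-[(tributylstannyl)methoxy]pent-2-en-1-yl}oxy)dimethylsilane | CCOC(OCC)[C@H](OC[Sn](CCCC)(CCCC)CCCC)/C(C)=C(\CO[Si](C)(C)C(C)(C)C)C
F13 | step 5 | (R,Z)-5,5-diethoxy-2,3-dimethyl-4-[(tributylstannyl)methoxy]pent-2-en-1-ol | CCOC(OCC)[C@H](OC[Sn](CCCC)(CCCC)CCCC)/C(C)=C(\CO)C
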